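**Strategy.** The target is cut at the central single bond of the diene into a bromo-oxane iodoalkene (from (R)-linalool) and an ethynyl bromohydrin. In the carbocycle (C1 carbinol, C2 CHBr, C4 side-chain carbon) the bromine-bearing C2 is treated as a one-carbon insert between C1 and C3. In the key step dibromocarbene adds to the enol ether double bond of an enantioenriched 3-alkynyl-1-silyloxycyclopentene, and strain-driven opening of the dibromocyclopropane gives the 2-bromocyclohex-2-enone. The five-membered ring grows by one atom, bromine arrives on C2, the carbonyl marks C1 for methyl addition, and the C4 stereocentre is carried through intact.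

Key step: step 3

Assumption: the (S)-antipode of p-tol-BINAP is taken to deliver hydride to the enone face that gives the 3S enol ether in step 2; if the sense is the reverse, the (R)-ligand is used with no other change.

Carbocycle numbering used below: C1 = C(CH3)(OH), C2 = CHBr, C3, C4 = CH bearing the side chain, C5, C6.

**Step 1**
Reactants: 1 3-ethoxycyclopent-2-en-1-one; 2 ethynyltri(propan-2-yl)silane
Product: 4 3-{[tri(propan-2-yl)silyl]ethynyl}cyclopent-2-en-1-one, via carbinol adduct 3 (not isolated)
Conditions: 2, n-BuLi, THF, −78 °C; add 1, −78 → 0 °C; then 1 M aq. HCl, rt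
Reagents that add atoms: water, O
Why: 1,2-addition of the lithium acetylide to the vinylogous ester followed by acid hydrolysis with allylic transposition (Stork–Danheiser transposition) should give the 3-alkynyl enone, and no stereocentre is formed.

**Step 2**
Reactants: 4 3-{[tri(propan-2-yl)silyl]ethynyl}cyclopent-2-en-1-one
Product: 5 dimethyl(phenyl){[(3S)-3-{[tri(propan-2-yl)silyl]ethynyl}cyclopent-1-en-1-yl]oxy}silane
Conditions: CuCl (5 mol %), NaOtBu (5 mol %), (S)-p-tol-BINAP (5 mol %), PhMe2SiH (1.2 equiv), toluene, 0 °C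
Reagents that add atoms: dimethylphenylsilane, C[SiH](C)c1ccccc1
Why: Copper hydride-catalysed asymmetric conjugate reduction (1,4-hydrosilylation) of a 3-substituted cyclopentenone, in which the bisphosphine-ligated Cu–H delivers hydride to one face of C3 and sets the 3S centre, σ-bond metathesis with the silane releases the enol ether with its double bond fixed at C1=C2, and the bulky silyl cap shields the alkyne terminus from 1,6-delivery.

**Step 3**
Reactants: 5 dimethyl(phenyl){[(3S)-3-{[tri(propan-2-yl)silyl]ethynyl}cyclopent-1-en-1-yl]oxy}silane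
Product: 7 (4S)-2-bromo-4-{[tri(propan-2-yl)silyl]ethynyl}cyclohex-2-en-1-one, via dibromocyclopropane 6 (not isolated)
Conditions: CHBr3 (1.3 equiv), KOtBu (1.2 equiv), pentane, −30 → 0 °C; filter; toluene, 60 °C; aq. NaHCO3 work-up
Reagents that add atoms: bromoform, BrC(Br)Br
Why: Dibromocarbene, formed by α-elimination from bromoform, adds in a cheletropic [2+1] reaction to the electron-rich enol ether bond to give the 6,6-dibromo-1-silyloxybicyclo[3.1.0]hexane 6, whose strain then drives loss of the bromide lying over the five-membered ring with concerted disrotatory two-electron electrocyclic opening of the ring-fusion bond to a 2-bromo-1-silyloxyallyl cation that sheds the silyl group to bromide and leaves the 2-bromo enone. The closest known reaction type is the one-carbon ring expansion of cyclic silyl enol ethers with dihalocarbenes to 2-halocycloalk-2-enones. The only ring closed is the three-membered one (concerted [2+1] cycloaddition); the six-membered ring is not closed but arises when the bond shared by the three- and five-membered rings breaks, so the cyclopentene grows by the carbene carbon, which becomes C2 and carries the bromine. No new stereocentre survives: the two cyclopropane centres (addition mainly anti to the alkynyl group) are erased on opening, both diastereomers of 6 converge on 7, and C4 keeps the configuration set in step 2. The step needs chemoselectivity for the enol ether over the alkyne (secured by the electron-rich alkene against a silyl-capped alkyne), insertion between C1 and C2 only (secured by the position of the enol ether double bond from step 2), and integrity of the acidic γ,propargylic C4–H (secured by consuming all butoxide with excess bromoform before 6 is opened thermally).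

**Step 4**
Reactants: 7 (4S)-2-bromo-4-{[tri(propan-2-yl)silyl]ethynyl}cyclohex-2-en-1-one
Product: 9 (2S,4S)-2-bromo-4-{[tri(propan-2-yl)silyl]ethynyl}cyclohexan-1-one, via lithium bromoenolate 8 (not isolated)
Conditions: LiBH(s-Bu)3 (1.1 equiv), THF, −78 °C; then AcOH, THF, −78 °C; pH 7 buffer, non-oxidative work-up
Reagents that add atoms: none
Why: Conjugate (1,4) hydride reduction of a β-unsubstituted cyclohexenone should give the α-bromo enolate 8, and kinetic axial C-protonation of its half-chair with the alkynyl group pseudo-equatorial places bromine equatorial, that is cis to the C4 substituent (2S).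

**Step 5**
Reactants: 9 (2S,4S)-2-bromo-4-{[tri(propan-2-yl)silyl]ethynyl}cyclohexan-1-one
Product: 10 (1R,2S,4S)-2-bromo-1-methyl-4-{[tri(propan-2-yl)silyl]ethynyl}cyclohexan-1-ol
Conditions: MeMgBr (3 equiv), anhydrous CeCl3 (3 equiv), THF, −78 °C; sat. aq. NH4Cl at −78 °C
Reagents that add atoms: methylmagnesium bromide, C[Mg]Br
Why: Cerium-mediated Grignard 1,2-addition to an α-bromo ketone, in which methyl enters anti to the C–Br bond (equatorial attack on the diequatorial chair or axial attack anti to axial bromine in the flipped chair, both leading to the same product) so that the new tertiary hydroxyl is axial and cis to bromine (1R), while the weakly basic organocerium should avoid enolisation.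

**Step 6**
Reactants: 10 (1R,2S,4S)-2-bromo-1-methyl-4-{[tri(propan-2-yl)silyl]ethynyl}cyclohexan-1-ol
Product: 11 (1R,2S,4S)-2-bromo-4-ethynyl-1-methylcyclohexan-1-ol
Conditions: TBAF (1.2 equiv), AcOH (1.2 equiv), THF, 0 °C → rt
Reagents that add atoms: none
Why: Fluoride-induced protodesilylation of the alkynylsilane, buffered so that the tertiary alkoxide does not build up; the equatorial bromide has neither an antiperiplanar hydrogen nor an antiperiplanar oxygen, so elimination and epoxide closure should not compete.

**Step 7**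
Reactants: 12 (3R)-3,7-dimethylocta-1,6-dien-3-ol [(R)-linalool]
Product: 13 (3S,6R)-3-bromo-6-ethenyl-2,2,6-trimethyloxane
Conditions: 2,4,4,6-tetrabromocyclohexa-2,5-dien-1-one (1.1 equiv), MeNO2, 0 °C → rt, dark; chromatography
Reagents that add atoms: 2,4,4,6-tetrabromocyclohexa-2,5-dien-1-one, O=C1C(Br)=CC(Br)(Br)C=C1Br
Why: Bromoetherification (6-endo Markovnikov opening of the bromonium ion of the trisubstituted alkene by the tertiary hydroxyl through a chair with bromine equatorial), in which C6 comes from (R)-linalool while C3 forms with little bias because methyl and vinyl compete for the equatorial site, so the (3S,6R) isomer (bromine trans to vinyl) is expected as one component to be separated from its C3 epimer and from oxolane regioisomers.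

**Step 8**
Reactants: 13 (3S,6R)-3-bromo-6-ethenyl-2,2,6-trimethyloxane
Product: 15 (2R,5S)-5-bromo-2,6,6-trimethyloxane-2-carbaldehyde, via ozonide 14 (not isolated)
Conditions: O3, CH2Cl2, −78 °C; then PPh3, −78 °C → rt
Reagents that add atoms: ozone, [O-][O+]=O
Why: Ozonolysis with reductive work-up cleaves the only alkene, and the aldehyde sits on a quaternary carbon and cannot epimerise.

**Step 9**
Reactants: 15 (2R,5S)-5-bromo-2,6,6-trimethyloxane-2-carbaldehyde
Product: 16 (3S,6R)-3-bromo-6-[(E)-2-iodoethenyl]-2,2,6-trimethyloxane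
Conditions: CrCl2 (6 equiv), CHI3 (2 equiv), THF, 0 °C → rt
Reagents that add atoms: iodoform, IC(I)I
Why: Takai olefination, in which the geminal dichromium species from iodoform adds to the hindered aldehyde and anti-elimination should give the (E)-iodoalkene, the unactivated secondary bromide being inert to CrCl2.

**Step 10**
Reactants: 11 (1R,2S,4S)-2-bromo-4-ethynyl-1-methylcyclohexan-1-ol; 16 (3S,6R)-3-bromo-6-[(E)-2-iodoethenyl]-2,2,6-trimethyloxane
Product: 18 (1R,2S,4S)-2-bromo-4-[(2E,4E)-5-[(2R,5S)-5-bromo-2,6,6-trimethyloxan-2-yl]penta-2,4-dien-2-yl]-1-methylcyclohexan-1-ol, via alkenylalane 17 (not isolated)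
Conditions: 11, Me3Al (3.5 equiv), Cp2ZrCl2 (0.3 equiv), H2O (1 equiv), CH2Cl2, −23 °C; volatiles removed; then 16, ZnCl2 (1 equiv), Pd(PPh3)4 (5 mol %), THF, rt; aq. potassium sodium tartrate
Reagents that add atoms: trimethylaluminium, C[Al](C)C
Why: Zirconium-catalysed syn-carboalumination of the terminal alkyne places methyl on the internal carbon and aluminium on the terminus (E-alkenylalane, the hydroxyl carried as its aluminium alkoxide), and Negishi coupling through zinc with the (E)-iodoalkene proceeds with retention at both partners to give the (2E,4E)-diene.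

**Compound list**

1 | 3-ethoxycyclopent-2-en-1-one | CCOC1=CC(=O)CC1 | starting material
2 | ethynyltri(propan-2-yl)silane | CC(C)[Si](C#C)(C(C)C)C(C)C | starting material
3 | 3-ethoxy-1-{[tri(propan-2-yl)silyl]ethynyl}cyclopent-2-en-1-ol (racemic, present as its lithium alkoxide) | CCOC1=CC(O)(C#C[Si](C(C)C)(C(C)C)C(C)C)CC1 | intermediate
4 | 3-{[tri(propan-2-yl)silyl]ethynyl}cyclopent-2-en-1-one | CC(C)[Si](C(C)C)(C(C)C)C#CC1=CC(=O)CC1 | intermediate
5 | dimethyl(phenyl){[(3S)-3-{[tri(propan-2-yl)silyl]ethynyl}cyclopent-1-en-1-yl]oxy}silane | CC(C)[Si](C(C)C)(C(C)C)C#C[C@H]1CCC(O[Si](C)(C)c2ccccc2)=C1 | intermediate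
6 | (1R,4S,5R)-6,6-dibromo-1-{[dimethyl(phenyl)silyl]oxy}-4-{[tri(propan-2-yl)silyl]ethynyl}bicyclo[3.1.0]hexane (CBr2 bridge anti to the alkynyl group) | CC(C)[Si](C(C)C)(C(C)C)C#C[C@H]1CC[C@]2(O[Si](C)(C)c3ccccc3)C(Br)(Br)[C@@H]21 | intermediate
7 | (4S)-2-bromo-4-{[tri(propan-2-yl)silyl]ethynyl}cyclohex-2-en-1-one | CC(C)[Si](C(C)C)(C(C)C)C#C[C@H]1CCC(=O)C(Br)=C1 | intermediate
8 | lithium (4S)-2-bromo-4-{[tri(propan-2-yl)silyl]ethynyl}cyclohex-1-en-1-olate | CC(C)[Si](C(C)C)(C(C)C)C#C[C@H]1CCC(O[Li])=C(Br)C1 | intermediate
9 | (2S,4S)-2-bromo-4-{[tri(propan-2-yl)silyl]ethynyl}cyclohexan-1-one (bromine cis to the alkynyl group) | CC(C)[Si](C(C)C)(C(C)C)C#C[C@H]1CCC(=O)[C@@H](Br)C1 | intermediate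
10 | (1R,2S,4S)-2-bromo-1-methyl-4-{[tri(propan-2-yl)silyl]ethynyl}cyclohexan-1-ol (OH, Br and alkynyl all cis) | CC(C)[Si](C(C)C)(C(C)C)C#C[C@H]1CC[C@@](C)(O)[C@@H](Br)C1 | intermediate
11 | (1R,2S,4S)-2-bromo-4-ethynyl-1-methylcyclohexan-1-ol | C#C[C@H]1CC[C@@](C)(O)[C@@H](Br)C1 | intermediate
12 | (3R)-3,7-dimethylocta-1,6-dien-3-ol [(R)-linalool] | C=C[C@](C)(O)CCC=C(C)C | starting material
13 | (3S,6R)-3-bromo-6-ethenyl-2,2,6-trimethyloxane (bromine trans to vinyl) | C=C[C@@]1(C)CC[C@H](Br)C(C)(C)O1 | intermediate
14 | 3-[(2R,5S)-5-bromo-2,6,6-trimethyloxan-2-yl]-1,2,4-trioxolane (mixture at the trioxolane carbon) | C1OOC(O1)[C@@]1(C)CC[C@H](Br)C(C)(C)O1 | intermediate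
15 | (2R,5S)-5-bromo-2,6,6-trimethyloxane-2-carbaldehyde | O=C[C@@]1(C)CC[C@H](Br)C(C)(C)O1 | intermediate
16 | (3S,6R)-3-bromo-6-[(E)-2-iodoethenyl]-2,2,6-trimethyloxane | I/C=C/[C@@]1(C)CC[C@H](Br)C(C)(C)O1 | intermediate
17 | {(E)-2-[(1S,3S,4R)-3-bromo-4-(dimethylalumanyloxy)-4-methylcyclohexyl]prop-1-en-1-yl}dimethylalumane | C[Al](C)/C=C(\C)[C@H]1CC[C@@](C)(O[Al](C)C)[C@@H](Br)C1 | intermediate
18 | (1R,2S,4S)-2-bromo-4-[(2E,4E)-5-[(2R,5S)-5-bromo-2,6,6-trimethyloxan-2-yl]penta-2,4-dien-2-yl]-1-methylcyclohexan-1-ol | C/C(=C\C=C\[C@@]1(C)CC[C@H](Br)C(C)(C)O1)[C@H]1CC[C@@](C)(O)[C@@H](Br)C1 | target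

**Step count and risks**

Total steps: 10. Longest linear sequence: 7 (steps 1–6, then step 10); steps 7–9 build the second fragment.

The three steps most likely to fail:

1. Step 2. Hydride may be transferred to the alkyne terminus (1,6-reduction or semireduction) instead of to C3, or the two enone faces may be poorly distinguished. The fallback sets out from 2 and comes back at 5, with the stereocentre made by carbometalation instead of hydride delivery. Rhodium-catalysed asymmetric conjugate alkynylation of cyclopent-2-en-1-one with 2 ([Rh(OAc)(C2H4)2]2, DTBM-SEGPHOS of the antipode that gives the 3S product, 1,4-dioxane, 80 °C) should give (3S)-3-{[tri(propan-2-yl)silyl]ethynyl}cyclopentan-1-one F1. Kinetic enolisation (LDA, PhMe2SiCl, THF, −78 °C) then gives 5 together with its regioisomer dimethyl(phenyl){[(4S)-4-{[tri(propan-2-yl)silyl]ethynyl}cyclopent-1-en-1-yl]oxy}silane F2. The two are separated on triethylamine-deactivated silica before step 3.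

2. Step 4. Hydride may add 1,2, a sec-butyl group may migrate from boron to the bromoenolate carbon, or protonation may be unselective. The fallback sets out from 7 and comes back at 9 by way of an isolable enol ether. B(C6F5)3-catalysed 1,4-hydrosilylation with Et3SiH (CH2Cl2, rt) should give {[(4S)-2-bromo-4-{[tri(propan-2-yl)silyl]ethynyl}cyclohex-1-en-1-yl]oxy}triethylsilane F3. Protodesilylation at low temperature (TBAF, AcOH, THF, −78 °C) with axial protonation then gives 9.

3. Step 10. The Lewis-acidic aluminium and zirconium species may ionise the bromide next to the aluminium alkoxide with a ring-contracting 1,2-shift, or methyl may be transferred instead of the alkenyl group in the coupling. The fallback sets out from 11 and comes back at 18 with the alkoxide donor removed. The tertiary alcohol is first masked (1-(trimethylsilyl)imidazole, CH2Cl2, rt) as {[(1R,2S,4S)-2-bromo-4-ethynyl-1-methylcyclohexyl]oxy}trimethylsilane F4. Carboalumination and coupling with 16 under the conditions of step 10 give {[(1R,2S,4S)-2-bromo-4-[(2E,4E)-5-[(2R,5S)-5-bromo-2,6,6-trimethyloxan-2-yl]penta-2,4-dien-2-yl]-1-methylcyclohexyl]oxy}trimethylsilane F5. 1 M HCl in THF at 0 °C returns 18.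

**Further compounds**

F1 | step 2 | (3S)-3-{[tri(propan-2-yl)silyl]ethynyl}cyclopentan-1-one | CC(C)[Si](C(C)C)(C(C)C)C#C[C@H]1CCC(=O)C1
F2 | step 2 | dimethyl(phenyl){[(4S)-4-{[tri(propan-2-yl)silyl]ethynyl}cyclopent-1-en-1-yl]oxy}silane | CC(C)[Si](C(C)C)(C(C)C)C#C[C@H]1CC=C(O[Si](C)(C)c2ccccc2)C1
F3 | step 4 | {[(4S)-2-bromo-4-{[tri(propan-2-yl)silyl]ethynyl}cyclohex-1-en-1-yl]oxy}triethylsilane | CC(C)[Si](C(C)C)(C(C)C)C#C[C@H]1CCC(O[Si](CC)(CC)CC)=C(Br)C1
F4 | step 10 | {[(1R,2S,4S)-2-bromo-4-ethynyl-1-methylcyclohexyl]oxy}trimethylsilane | C#C[C@H]1CC[C@@](C)(O[Si](C)(C)C)[C@@H](Br)C1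
F5 | step 10 | {[(1R,2S,4S)-2-bromo-4-[(2E,4E)-5-[(2R,5S)-5-bromo-2,6,6-trimethyloxan-2-yl]penta-2,4-dien-2-yl]-1-methylcyclohexyl]oxy}trimethylsilane | C/C(=C\C=C\[C@@]1(C)CC[C@H](Br)C(C)(C)O1)[C@H]1CC[C@@](C)(O[Si](C)(C)C)[C@@H](Br)C1
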